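**Retrosynthetic overview**
- Feature used: in ring A, C4a (bearing the C4 carbonyl) lies on a local twofold axis running through C4a and C7. Its two ortho carbons, C8a (bonded to O1) and C5 (bearing the 5-OH), are equivalent, as are the 6-OMe and 8-OMe groups. Both ortho oxygens can therefore start as bromine on a syringic-acid-derived aroyl unit.
- Target ⇐ hydrogenolysis of three benzyl ethers ⇐ copper hydroxylation of C5–Br ⇐ 5-bromoflavone.
- Ring C is the only ring formed (rings A and B are bought as arenes): the O1–C8a bond is closed by intramolecular Cu-catalysed O-arylation of the enolised diaryl 1,3-diketone at one of the two equivalent C–Br bonds.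
- Diketone ⇐ C-acylation of the lithium enolate of 2,5-bis(benzyloxy)-4-methoxyacetophenone (from 2-methoxyhydroquinone) with 4-(benzyloxy)-2,6-dibromo-3,5-dimethoxybenzoyl chloride (from syringic acid).

Key step: step 7

Remark: the target has no stereocentre and no configurationally stable axis, so "single enantiomer" has no consequence here; the route delivers the achiral compound.

**Route**

Step 1
Reactants: 1 syringic acid; 2 benzyl bromide
Product: 4 4-(benzyloxy)-3,5-dimethoxybenzoic acid, via benzyl ester 3 (not isolated)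
Conditions: BnBr (2.4 equiv), K2CO3 (3 equiv), DMF, 60 °C; then 2 M NaOH, MeOH, 60 °C; HCl to pH 2
Reagents that add atoms: benzyl bromide (compound 2), BrCc1ccccc1; sodium hydroxide, [Na+].[OH-]
Why: Williamson alkylation of the phenoxide and carboxylate is followed by acyl-oxygen saponification of the still unhindered benzyl ester; the ester is cleaved at this stage because a 2,6-dibromobenzoate formed later would resist hydrolysis.

Step 2
Reactants: 4 4-(benzyloxy)-3,5-dimethoxybenzoic acid
Product: 5 4-(benzyloxy)-2,6-dibromo-3,5-dimethoxybenzoic acid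
Conditions: Br2 (2.2 equiv), NaOAc (2.5 equiv), AcOH, rt → 50 °C, dark
Reagents that add atoms: bromine, BrBr
Why: electrophilic aromatic bromination at C2 and C6, the only free ring positions, each ortho to one OMe and para to the other; acetate buffers HBr so the benzyl ether survives, and limiting bromine to just over two equivalents guards against ipso-bromodecarboxylation.

Step 3
Reactants: 5 4-(benzyloxy)-2,6-dibromo-3,5-dimethoxybenzoic acid
Product: 6 4-(benzyloxy)-2,6-dibromo-3,5-dimethoxybenzoyl chloride
Conditions: (COCl)2 (1.5 equiv), cat. DMF, CH2Cl2, 0 °C → rt; evaporate, use crude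
Reagents that add atoms: oxalyl chloride, O=C(Cl)C(=O)Cl
Why: chlorination of the acid through the catalytic chloroiminium (Vilsmeier-type) species works on di-ortho-substituted benzoic acids and leaves aryl ethers and aryl bromides untouched.

Step 4
Reactants: 7 2-methoxyhydroquinone
Product: 9 1-(2,5-dihydroxy-4-methoxyphenyl)ethan-1-one, via difluoroboron chelate 8 (not isolated)
Conditions: AcOH, BF3·OEt2 (3 equiv), 90 °C; then 1 M HCl/MeOH, 60 °C
Reagents that add atoms: acetic acid, CC(=O)O
Why: BF3-mediated Friedel–Crafts C-acylation of the free phenol should go to C5 of the hydroquinone, the one unhindered position activated by two donors (para to OMe, ortho to OH); the ketone is held as its O–BF2 chelate, which blocks a second acylation and is released by acidic methanolysis together with any aryl acetate.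

Step 5
Reactants: 9 1-(2,5-dihydroxy-4-methoxyphenyl)ethan-1-one; 2 benzyl bromide
Product: 10 1-[2,5-bis(benzyloxy)-4-methoxyphenyl]ethan-1-one
Conditions: BnBr (2.5 equiv), K2CO3 (3 equiv), cat. KI, DMF, 70 °C, N2
Reagents that add atoms: benzyl bromide (compound 2), BrCc1ccccc1
Why: Williamson etherification of both phenols, with DMF and heat to alkylate the hydrogen-bonded 2-OH and nitrogen to keep the hydroquinone from oxidising.

Step 6
Reactants: 10 1-[2,5-bis(benzyloxy)-4-methoxyphenyl]ethan-1-one; 6 4-(benzyloxy)-2,6-dibromo-3,5-dimethoxybenzoyl chloride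
Product: 12 1-[4-(benzyloxy)-2,6-dibromo-3,5-dimethoxyphenyl]-3-[2,5-bis(benzyloxy)-4-methoxyphenyl]propane-1,3-dione, via lithium enolate 11 (not isolated)
Conditions: LiHMDS (2.2 equiv), THF, −78 °C; then 6 (0.95 equiv) in THF, −78 → 0 °C; aq. NH4Cl/1 M HCl
Reagents that add atoms: none
Why: crossed Claisen-type C-acylation of a preformed lithium enolate of an aryl methyl ketone by an aroyl chloride, with the second equivalent of base deprotonating the diketone as it forms so that proton transfer does not stall conversion and diacylation is suppressed.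

Step 7
Reactants: 12 1-[4-(benzyloxy)-2,6-dibromo-3,5-dimethoxyphenyl]-3-[2,5-bis(benzyloxy)-4-methoxyphenyl]propane-1,3-dione
Product: 13 7-(benzyloxy)-2-[2,5-bis(benzyloxy)-4-methoxyphenyl]-5-bromo-6,8-dimethoxy-4H-chromen-4-one
Conditions: CuI (10 mol%), 1,10-phenanthroline (20 mol%), Cs2CO3 (1.5 equiv), dry degassed DMF, 90 °C, Ar
Reagents that add atoms: none
Why: Cs2CO3 converts 12 into its enolate, which binds Cu(I)–phenanthroline through oxygen; oxidative addition of the adjacent ortho C–Br bond, helped by chelation to the aroyl oxygen, and C–O reductive elimination from the aryl–copper enolate form O1–C8a. The closest known reaction type is the copper-catalysed intramolecular Ullmann O-arylation of 1-(2-haloaryl)-1,3-diketones to flavones and chromones. Ring C closes as a six-membered pyranone by attack of the enolate oxygen on the B-ring side (the future O1) on the aryl carbon with bromide leaving, formally a 6-exo closure; the other enolate oxygen or the central carbon could only form a four-membered ring and cannot compete. No stereocentre is formed. The selectivity needed is reaction at exactly one C–Br bond: the two bromines are equivalent through the twofold symmetry of the aroyl ring, so either closure gives the same product, and after closure no internal nucleophile remains, so C5–Br is kept by holding the temperature at 90 °C and excluding water. The three alkoxy donors on the ring rule out an uncatalysed SNAr pathway, which is why copper is used.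

Step 8
Reactants: 13 7-(benzyloxy)-2-[2,5-bis(benzyloxy)-4-methoxyphenyl]-5-bromo-6,8-dimethoxy-4H-chromen-4-one
Product: 14 7-(benzyloxy)-2-[2,5-bis(benzyloxy)-4-methoxyphenyl]-5-hydroxy-6,8-dimethoxy-4H-chromen-4-one
Conditions: Cu(acac)2 (5 mol%), N,N'-bis(4-hydroxy-2,6-dimethylphenyl)oxalamide (5 mol%), LiOH·H2O (2.2 equiv), DMSO/H2O 4:1, 80 °C; then 1 M HCl
Reagents that add atoms: lithium hydroxide, [Li+].[OH-]
Why: copper-catalysed Ullmann-type hydroxylation of an aryl bromide, in which the peri C4 carbonyl can chelate copper at the C5–Br bond and the small hydroxide nucleophile tolerates the two ortho substituents; the product is held as a chelated 5-phenoxide.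

Step 9
Reactants: 14 7-(benzyloxy)-2-[2,5-bis(benzyloxy)-4-methoxyphenyl]-5-hydroxy-6,8-dimethoxy-4H-chromen-4-one
Product: 15 2-(2,5-dihydroxy-4-methoxyphenyl)-5,7-dihydroxy-6,8-dimethoxy-4H-chromen-4-one (target)
Conditions: H2 (1 atm), 10% Pd/C, THF/MeOH 1:1, rt; filter and concentrate under Ar
Reagents that add atoms: none
Why: palladium-catalysed hydrogenolysis of the three aryl benzyl ethers is much faster than reduction of the vinylogous-ester C2=C3 bond of the chromone, and air is excluded because the freed 2′,5′-hydroquinone is oxidisable.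

**Compound list**
1 | syringic acid (4-hydroxy-3,5-dimethoxybenzoic acid) | COc1cc(C(=O)O)cc(OC)c1O | starting material
2 | benzyl bromide | BrCc1ccccc1 | starting material
3 | benzyl 4-(benzyloxy)-3,5-dimethoxybenzoate | COc1cc(C(=O)OCc2ccccc2)cc(OC)c1OCc1ccccc1 | intermediate (not isolated)
4 | 4-(benzyloxy)-3,5-dimethoxybenzoic acid | COc1cc(C(=O)O)cc(OC)c1OCc1ccccc1 | intermediate
5 | 4-(benzyloxy)-2,6-dibromo-3,5-dimethoxybenzoic acid | COc1c(Br)c(C(=O)O)c(Br)c(OC)c1OCc1ccccc1 | intermediate
6 | 4-(benzyloxy)-2,6-dibromo-3,5-dimethoxybenzoyl chloride | COc1c(Br)c(C(Cl)=O)c(Br)c(OC)c1OCc1ccccc1 | intermediate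
7 | 2-methoxyhydroquinone (2-methoxybenzene-1,4-diol) | COc1cc(O)ccc1O | starting material
8 | difluoroboron chelate of ketone 9 (2,2-difluoro-6-hydroxy-7-methoxy-4-methyl-1,3,2-benzodioxaborinin-3-ium-2-uide; O2′–BF2←O=C) | COc1cc2c(cc1O)C(C)=[O+][B-](F)(F)O2 | intermediate (not isolated)
9 | 1-(2,5-dihydroxy-4-methoxyphenyl)ethan-1-one | COc1cc(O)c(C(C)=O)cc1O | intermediate
10 | 1-[2,5-bis(benzyloxy)-4-methoxyphenyl]ethan-1-one | COc1cc(OCc2ccccc2)c(C(C)=O)cc1OCc1ccccc1 | intermediate
11 | lithium 1-[2,5-bis(benzyloxy)-4-methoxyphenyl]ethen-1-olate | [Li+].[O-]C(=C)c1cc(OCc2ccccc2)c(OC)cc1OCc1ccccc1 | intermediate (not isolated)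
12 | 1-[4-(benzyloxy)-2,6-dibromo-3,5-dimethoxyphenyl]-3-[2,5-bis(benzyloxy)-4-methoxyphenyl]propane-1,3-dione (drawn as diketone; largely enolised) | COc1cc(OCc2ccccc2)c(C(=O)CC(=O)c2c(Br)c(OC)c(OCc3ccccc3)c(OC)c2Br)cc1OCc1ccccc1 | intermediate
13 | 7-(benzyloxy)-2-[2,5-bis(benzyloxy)-4-methoxyphenyl]-5-bromo-6,8-dimethoxy-4H-chromen-4-one | COc1cc(OCc2ccccc2)c(-c2cc(=O)c3c(Br)c(OC)c(OCc4ccccc4)c(OC)c3o2)cc1OCc1ccccc1 | intermediate
14 | 7-(benzyloxy)-2-[2,5-bis(benzyloxy)-4-methoxyphenyl]-5-hydroxy-6,8-dimethoxy-4H-chromen-4-one | COc1cc(OCc2ccccc2)c(-c2cc(=O)c3c(O)c(OC)c(OCc4ccccc4)c(OC)c3o2)cc1OCc1ccccc1 | intermediate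
15 | 2-(2,5-dihydroxy-4-methoxyphenyl)-5,7-dihydroxy-6,8-dimethoxy-4H-chromen-4-one | COc1cc(O)c(-c2cc(=O)c3c(O)c(OC)c(O)c(OC)c3o2)cc1O | target

**Step count**
Total steps: 9. Longest linear sequence: 7 steps (steps 1, 2, 3, 6, 7, 8, 9 from syringic acid); the acetophenone branch (steps 4, 5) joins at step 6.

**Steps most likely to fail, with fallbacks**

Step 7. The C–Br bond that must react is flanked by an OMe group and a twisted aroyl group, so oxidative addition to copper may be slow, and protodebromination or retro-Claisen cleavage of the diketone could take over. The fallback makes the O1–C8a bond earlier with hydroxide and closes ring C by classical cyclodehydration. It sets out from dibromo acid 5. Carboxylate-directed copper-catalysed hydroxylation of one ortho C–Br bond (cat. Cu2O, aq. KOH, 80 °C, run to partial conversion with recovery of 5) should give 4-(benzyloxy)-2-bromo-6-hydroxy-3,5-dimethoxybenzoic acid F1. Acetone/SOCl2/DMAP in DME should convert this into 7-(benzyloxy)-5-bromo-6,8-dimethoxy-2,2-dimethyl-4H-1,3-benzodioxin-4-one F2. Lithium enolate 11 (from 10, LiHMDS, THF, −78 → 0 °C) should open the dioxinone at its carbonyl, with loss of acetone, to 1-[4-(benzyloxy)-2-bromo-6-hydroxy-3,5-dimethoxyphenyl]-3-[2,5-bis(benzyloxy)-4-methoxyphenyl]propane-1,3-dione F3. Cyclodehydration (cat. p-TsOH, toluene, 90 °C) then comes back to the route at bromoflavone 13.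

Step 8. Hydroxide may add at C2 and open the pyranone, or the di-ortho-substituted C5–Br bond may be reduced instead of oxygenated. The fallback sets out from 13 and uses methoxide, then removes the peri methyl together with the benzyl groups. Copper-mediated methoxylation (NaOMe, CuBr, DMF/MeOH, 100 °C) should give 7-(benzyloxy)-2-[2,5-bis(benzyloxy)-4-methoxyphenyl]-5,6,8-trimethoxy-4H-chromen-4-one F4. BCl3 with pentamethylbenzene in CH2Cl2 (−78 → 0 °C) should then cleave the three benzyl ethers and, through chelation to the C4 carbonyl, only the 5-OMe group. This comes back to the route at target 15 and replaces step 9 as well.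

Step 6. The acid chloride carbonyl is shielded by two ortho bromines, so attack by the enolate may be sluggish and O-acylation to the enol ester may compete. The fallback sets out from acid chloride 6 and uses the less hindered aldehyde oxidation level. Reduction with LiAlH(OtBu)3 (THF, −78 °C) should give 4-(benzyloxy)-2,6-dibromo-3,5-dimethoxybenzaldehyde F5. Aldol addition of lithium enolate 11 (THF, −78 °C, cold quench) should give racemic 3-[4-(benzyloxy)-2,6-dibromo-3,5-dimethoxyphenyl]-1-[2,5-bis(benzyloxy)-4-methoxyphenyl]-3-hydroxypropan-1-one F6. Oxidation of the β-hydroxy ketone with Dess–Martin periodinane (CH2Cl2, rt) comes back to the route at diketone 12.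

**Further compounds**
F1 | step 7 | 4-(benzyloxy)-2-bromo-6-hydroxy-3,5-dimethoxybenzoic acid | COc1c(O)c(C(=O)O)c(Br)c(OC)c1OCc1ccccc1
F2 | step 7 | 7-(benzyloxy)-5-bromo-6,8-dimethoxy-2,2-dimethyl-4H-1,3-benzodioxin-4-one | COc1c(Br)c2C(=O)OC(C)(C)Oc2c(OC)c1OCc1ccccc1
F3 | step 7 | 1-[4-(benzyloxy)-2-bromo-6-hydroxy-3,5-dimethoxyphenyl]-3-[2,5-bis(benzyloxy)-4-methoxyphenyl]propane-1,3-dione | COc1cc(OCc2ccccc2)c(C(=O)CC(=O)c2c(Br)c(OC)c(OCc3ccccc3)c(OC)c2O)cc1OCc1ccccc1
F4 | step 8 | 7-(benzyloxy)-2-[2,5-bis(benzyloxy)-4-methoxyphenyl]-5,6,8-trimethoxy-4H-chromen-4-one | COc1cc(OCc2ccccc2)c(-c2cc(=O)c3c(OC)c(OC)c(OCc4ccccc4)c(OC)c3o2)cc1OCc1ccccc1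
F5 | step 6 | 4-(benzyloxy)-2,6-dibromo-3,5-dimethoxybenzaldehyde | COc1c(Br)c(C=O)c(Br)c(OC)c1OCc1ccccc1
F6 | step 6 | 3-[4-(benzyloxy)-2,6-dibromo-3,5-dimethoxyphenyl]-1-[2,5-bis(benzyloxy)-4-methoxyphenyl]-3-hydroxypropan-1-one (racemic) | COc1cc(OCc2ccccc2)c(C(=O)CC(O)c2c(Br)c(OC)c(OCc3ccccc3)c(OC)c2Br)cc1OCc1ccccc1
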